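Everything rests on cutting the O1–C2 bond of ring C. The aryl carbon C1′ attached to C2 has two bulky neighbours in ring B, C6′ with its 1,1-dimethylallyl group and C2′ at the pyran fusion, so C2 travels as a linear sp carbon until ring C is closed. A 5-ethynylchromene (ring B) adds as its acetylide to a ring A aldehyde. Oxidation and desilylation then give a 2-hydroxyaryl alkynone. Diethylamine adds to the alkyne carbon next to ring B, the phenol displaces it, and O1–C2 and ring C form in one operation. The 1,1-dimethylallyl group is meta to O4′, out of reach of a Claisen shift, and is built by aldehyde α-arylation and methylenation.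

Key step: step 15

Remark: the target has no stereocentre and its SMILES leaves the hindered C2–C1′ axis undefined, so this axis is not controlled; 2-bromo-4,5-dimethoxybenzonitrile is taken as a catalogue compound.

**Ring B**

Step 1
Reactants: 1 2-bromo-4,5-dimethoxybenzonitrile
Product: 2 2-bromo-4,5-dihydroxybenzonitrile
Conditions: BBr3 (3 equiv), CH2Cl2, −78 °C → rt; then H2O
Reagents that add atoms: none
Why: BBr3 ether cleavage of both aryl methyl ethers (through a cyclic catechol borate that water hydrolyses) is standard for veratrole-type nitriles, and neither C≡N nor C–Br reacts.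

Step 2
Reactants: 2 2-bromo-4,5-dihydroxybenzonitrile
Product: 3 2-bromo-5-hydroxy-4-(methoxymethoxy)benzonitrile
Conditions: MOMCl (1.05 equiv), K2CO3 (1.0 equiv), acetone, 0 °C → rt
Reagents that add atoms: chloromethyl methyl ether, COCCl
Why: Williamson-type O-alkylation with only one equivalent of base: the 4-OH, para to the nitrile, is clearly the more acidic hydroxyl, so its phenoxide is formed and capped first and the 5-OH stays free.

Step 3
Reactants: 3 2-bromo-5-hydroxy-4-(methoxymethoxy)benzonitrile; 4 3-chloro-3-methylbut-1-yne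
Product: 5 2-bromo-4-(methoxymethoxy)-5-[(2-methylbut-3-yn-2-yl)oxy]benzonitrile
Conditions: DBU (1.3 equiv), CuCl2·2H2O (1 mol %), MeCN, 0 °C → rt
Reagents that add atoms: none
Why: Copper-catalysed propargylic etherification of a phenol by a tertiary propargylic chloride runs at or below room temperature, suits acidic electron-poor phenols and leaves C–Br, C≡N and the acetal alone.

Step 4
Reactants: 5 2-bromo-4-(methoxymethoxy)-5-[(2-methylbut-3-yn-2-yl)oxy]benzonitrile
Product: 7 6-bromo-8-(methoxymethoxy)-2,2-dimethyl-2H-chromene-5-carbonitrile, via allenylphenol 6 (not isolated)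
Conditions: PhNEt2, 185 °C
Reagents that add atoms: none
Why: Aromatic propargyl Claisen rearrangement to allenylphenol 6, 1,5-hydrogen shift and oxa-6π electrocyclisation build the 2,2-dimethylpyran, and since the other ortho position carries the MOM ether the ring can fuse only at the carbon next to the nitrile (the later C2′).

Step 5
Reactants: 7 6-bromo-8-(methoxymethoxy)-2,2-dimethyl-2H-chromene-5-carbonitrile; 8 isobutyraldehyde
Product: 9 8-(methoxymethoxy)-2,2-dimethyl-6-(2-methyl-1-oxopropan-2-yl)-2H-chromene-5-carbonitrile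
Conditions: [Pd(allyl)Cl]2 (2 mol %), 1,2,3,4,5-pentaphenyl-1′-(di-tert-butylphosphino)ferrocene (Q-phos, 8 mol %), Cs2CO3 (2 equiv), THF, 85 °C, sealed tube
Reagents that add atoms: none
Why: Palladium-catalysed α-arylation of an α-branched aldehyde: the ortho nitrile accelerates oxidative addition yet is linear and small, the bulky electron-rich ferrocenyl phosphine drives reductive elimination to the quaternary benzylic carbon, and product 9 has no α-hydrogen left for further reaction.

Step 6
Reactants: 9 8-(methoxymethoxy)-2,2-dimethyl-6-(2-methyl-1-oxopropan-2-yl)-2H-chromene-5-carbonitrile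
Product: 10 8-(methoxymethoxy)-2,2-dimethyl-6-(2-methylbut-3-en-2-yl)-2H-chromene-5-carbonitrile
Conditions: Ph3PCH3Br (1.5 equiv), KOtBu (1.4 equiv), THF, 0 °C → rt
Reagents that add atoms: methyltriphenylphosphonium bromide, C[P+](c1ccccc1)(c1ccccc1)c1ccccc1.[Br-]
Why: Wittig methylenation of a non-enolisable aldehyde completes the 1,1-dimethylallyl group at the later C6′, and nitrile, acetal and chromene are inert to the ylide.

Step 7
Reactants: 10 8-(methoxymethoxy)-2,2-dimethyl-6-(2-methylbut-3-en-2-yl)-2H-chromene-5-carbonitrile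
Product: 12 8-(methoxymethoxy)-2,2-dimethyl-6-(2-methylbut-3-en-2-yl)-2H-chromene-5-carbaldehyde, via aluminated aldimine 11 (not isolated)
Conditions: iBu2AlH (1.3 equiv), toluene, −78 → −20 °C; then 1 M aq. citric acid, 0 °C
Reagents that add atoms: water, O
Why: Partial reduction of a nitrile with iBu2AlH: hydride reaches the linear C≡N group although both ortho positions are filled, aluminated aldimine 11 resists a second hydride, and cold dilute citric acid hydrolyses it faster than it attacks the MOM ether.

Step 8
Reactants: 12 8-(methoxymethoxy)-2,2-dimethyl-6-(2-methylbut-3-en-2-yl)-2H-chromene-5-carbaldehyde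
Product: 13 5-ethynyl-8-(methoxymethoxy)-2,2-dimethyl-6-(2-methylbut-3-en-2-yl)-2H-chromene
Conditions: dimethyl (1-diazo-2-oxopropyl)phosphonate (2 equiv), K2CO3 (3 equiv), MeOH/THF, rt → 40 °C
Reagents that add atoms: dimethyl (1-diazo-2-oxopropyl)phosphonate, COP(=O)(OC)C(=[N+]=[N-])C(C)=O
Why: Seyferth–Gilbert homologation in its Ohira–Bestmann form converts non-enolisable aryl aldehydes into terminal alkynes under mild carbonate/methanol conditions that none of the other groups notice.

**Ring A**

Step 9
Reactants: 14 2,4,6-trihydroxybenzaldehyde; 15 prenyl bromide (1-bromo-3-methylbut-2-ene)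
Product: 16 2,4,6-trihydroxy-3-(3-methylbut-2-enyl)benzaldehyde
Conditions: DBU (1.0 equiv), 15 (0.9 equiv), THF, 0 °C → rt
Reagents that add atoms: none
Why: Base-mediated C-alkylation of the ambident phloroglucinol-type phenoxide with an allylic bromide; C3 and C5 of 14 are equivalent, so only one mono-C-prenyl product is possible, and a deficit of 15 holds back double alkylation.

Step 10
Reactants: 16 2,4,6-trihydroxy-3-(3-methylbut-2-enyl)benzaldehyde
Product: 17 2-hydroxy-4,6-bis(methoxymethoxy)-3-(3-methylbut-2-enyl)benzaldehyde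
Conditions: MOMCl (2.2 equiv), iPr2NEt (2.5 equiv), CH2Cl2, 0 °C → rt
Reagents that add atoms: chloromethyl methyl ether, COCCl
Why: Selective O-alkylation: the unchelated 4-OH and the less hindered of the two chelated hydroxyls (6-OH) react, whereas the 2-OH, locked in a hydrogen bond to the formyl group and shielded by the neighbouring prenyl chain, stays free and is the oxygen that becomes O1 next to C8.

Step 11
Reactants: 17 2-hydroxy-4,6-bis(methoxymethoxy)-3-(3-methylbut-2-enyl)benzaldehyde
Product: 18 4,6-bis(methoxymethoxy)-3-(3-methylbut-2-enyl)-2-(triisopropylsilyloxy)benzaldehyde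
Conditions: iPr3SiCl (1.5 equiv), imidazole (3 equiv), DMAP (cat.), DMF, 40 °C
Reagents that add atoms: chlorotriisopropylsilane, CC(C)[Si](Cl)(C(C)C)C(C)C
Why: Silyl ether formation masks the acidic phenol for the acetylide step, and the bulky triisopropylsilyl group is chosen because it resists O-to-O silyl transfer to a neighbouring alkoxide.

**Union, ring C and endgame**

Step 12
Reactants: 13 5-ethynyl-8-(methoxymethoxy)-2,2-dimethyl-6-(2-methylbut-3-en-2-yl)-2H-chromene; 18 4,6-bis(methoxymethoxy)-3-(3-methylbut-2-enyl)-2-(triisopropylsilyloxy)benzaldehyde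
Product: 20 racemic 1-[4,6-bis(methoxymethoxy)-3-(3-methylbut-2-enyl)-2-(triisopropylsilyloxy)phenyl]-3-[8-(methoxymethoxy)-2,2-dimethyl-6-(2-methylbut-3-en-2-yl)-2H-chromen-5-yl]prop-2-yn-1-ol, via lithium acetylide 19 (not isolated)
Conditions: n-BuLi (1.0 equiv), THF, −78 °C; then 18, −78 → −40 °C; AcOH quench at −40 °C
Reagents that add atoms: none
Why: 1,2-Addition of a lithium acetylide to an aldehyde: the rod-shaped nucleophile keeps the crowded ring B away from the doubly ortho-substituted formyl group, and the new carbinol centre forms as a racemate that step 13 erases.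

Step 13
Reactants: 20 racemic propargylic alcohol
Product: 21 1-[4,6-bis(methoxymethoxy)-3-(3-methylbut-2-enyl)-2-(triisopropylsilyloxy)phenyl]-3-[8-(methoxymethoxy)-2,2-dimethyl-6-(2-methylbut-3-en-2-yl)-2H-chromen-5-yl]prop-2-yn-1-one
Conditions: MnO2 (activated, 20 equiv), CH2Cl2, rt
Reagents that add atoms: none
Why: MnO2 oxidation is selective for the doubly activated (benzylic and propargylic) alcohol and leaves alkenes, acetals and the silyl ether untouched.

Step 14
Reactants: 21 O-silyl alkynone
Product: 22 1-[2-hydroxy-4,6-bis(methoxymethoxy)-3-(3-methylbut-2-enyl)phenyl]-3-[8-(methoxymethoxy)-2,2-dimethyl-6-(2-methylbut-3-en-2-yl)-2H-chromen-5-yl]prop-2-yn-1-one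
Conditions: Bu4NF/AcOH (1:1, 1.2 equiv), THF, 0 °C
Reagents that add atoms: none
Why: Fluoride-induced cleavage of an aryl silyl ether; acetic acid buffering protonates the phenoxide at once, so the chelated phenol 22 can be isolated before any uncontrolled ring closure, and MOM ethers are stable.

Step 15
Reactants: 22 2-hydroxyaryl alkynone
Product: 24 5,7-bis(methoxymethoxy)-2-[8-(methoxymethoxy)-2,2-dimethyl-6-(2-methylbut-3-en-2-yl)-2H-chromen-5-yl]-8-(3-methylbut-2-enyl)-4H-chromen-4-one, via enaminone 23 (not isolated)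
Conditions: Et2NH (10 equiv), EtOH, rt → 60 °C
Reagents that add atoms: none
Why: Et2NH adds in a conjugate sense to the alkyne carbon bonded to C1′ and gives the push–pull (E)-enaminone 23; the chelated 2-OH then attacks this same carbon, and loss of Et2NH from the adduct leaves the pyranone (addition–elimination, net oxa-Michael). The closest known reaction type is the secondary-amine-mediated cyclisation of 2-hydroxyaryl alkynones to flavones and chromones. Ring C closes in a formal 6-endo-dig mode (6-endo-trig at the enaminone stage), only the O1–C2 bond is formed, and no stereocentre is created. The selectivity needed is 6-endo over 5-exo (aurone), and it is secured because the amine turns the carbon that must become C2 into the only electrophilic site that carries a leaving group, while the α-carbon becomes nucleophilic. Access is secured by the substrate: the reacting carbon is sp-hybridised and stands outside the cleft between the C6′ 1,1-dimethylallyl group and the pyran CH on C2′, and strain between NEt2 and ring B in 23 favours expulsion of the amine. MOM ethers, the isolated alkenes and the chromene are inert to a secondary amine in ethanol.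

Step 16
Reactants: 24 flavone tris-MOM ether
Product: 27 3-hydroxy-5,7-bis(methoxymethoxy)-2-[8-(methoxymethoxy)-2,2-dimethyl-6-(2-methylbut-3-en-2-yl)-2H-chromen-5-yl]-8-(3-methylbut-2-enyl)-4H-chromen-4-one, via 3-lithioflavone 25 (not isolated), via 3-boronate 26 (not isolated)
Conditions: LiN(iPr)2 (1.5 equiv), THF, −78 °C; B(OMe)3 (4 equiv), −78 → 0 °C; AcOH (2 equiv), 30% aq. H2O2, 0 °C → rt
Reagents that add atoms: hydrogen peroxide, OO
Why: Carbonyl-directed C3 lithiation of a flavone (kinetically favoured at −78 °C over the C8 benzylic methylene), borylation and boronate oxidation is a known flavone-to-flavonol sequence, and H2O2 attacks only the C–B bond because the isolated alkenes are not epoxidised without a peracid or metal catalyst.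

Step 17
Reactants: 27 flavonol tris-MOM ether
Product: 28 3,5,7-trihydroxy-2-[8-hydroxy-2,2-dimethyl-6-(2-methylbut-3-en-2-yl)-2H-chromen-5-yl]-8-(3-methylbut-2-enyl)-4H-chromen-4-one (CNP0241222.0)
Conditions: 3 M aq. HCl/MeOH (1:5), 40 °C, stopped at full conversion
Reagents that add atoms: none
Why: Acid-catalysed acetal exchange with methanol removes the three phenolic MOM groups, and dilute acid at mild temperature is chosen because acetal cleavage is much faster than protonation of the prenyl, 1,1-dimethylallyl or chromene double bonds.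

**Compound list**

1 | 2-bromo-4,5-dimethoxybenzonitrile | N#Cc1cc(OC)c(OC)cc1Br | starting material
2 | 2-bromo-4,5-dihydroxybenzonitrile | N#Cc1cc(O)c(O)cc1Br | intermediate
3 | 2-bromo-5-hydroxy-4-(methoxymethoxy)benzonitrile | N#Cc1cc(O)c(OCOC)cc1Br | intermediate
4 | 3-chloro-3-methylbut-1-yne | C#CC(C)(C)Cl | starting material
5 | 2-bromo-4-(methoxymethoxy)-5-[(2-methylbut-3-yn-2-yl)oxy]benzonitrile | N#Cc1cc(OC(C)(C)C#C)c(OCOC)cc1Br | intermediate
6 | 6-bromo-3-hydroxy-4-(methoxymethoxy)-2-(3-methylbuta-1,2-dienyl)benzonitrile (allenylphenol, not isolated) | N#Cc1c(Br)cc(OCOC)c(O)c1C=C=C(C)C | intermediate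
7 | 6-bromo-8-(methoxymethoxy)-2,2-dimethyl-2H-chromene-5-carbonitrile | N#Cc1c(Br)cc(OCOC)c2OC(C)(C)C=Cc12 | intermediate
8 | isobutyraldehyde | CC(C)C=O | starting material
9 | 8-(methoxymethoxy)-2,2-dimethyl-6-(2-methyl-1-oxopropan-2-yl)-2H-chromene-5-carbonitrile | N#Cc1c(C(C)(C)C=O)cc(OCOC)c2OC(C)(C)C=Cc12 | intermediate
10 | 8-(methoxymethoxy)-2,2-dimethyl-6-(2-methylbut-3-en-2-yl)-2H-chromene-5-carbonitrile | N#Cc1c(C(C)(C)C=C)cc(OCOC)c2OC(C)(C)C=Cc12 | intermediate
11 | N-(diisobutylalumanyl)aldimine of 12 (not isolated) | CC(C)C[Al](CC(C)C)N=Cc1c(C(C)(C)C=C)cc(OCOC)c2OC(C)(C)C=Cc12 | intermediate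
12 | 8-(methoxymethoxy)-2,2-dimethyl-6-(2-methylbut-3-en-2-yl)-2H-chromene-5-carbaldehyde | O=Cc1c(C(C)(C)C=C)cc(OCOC)c2OC(C)(C)C=Cc12 | intermediate
13 | 5-ethynyl-8-(methoxymethoxy)-2,2-dimethyl-6-(2-methylbut-3-en-2-yl)-2H-chromene | C#Cc1c(C(C)(C)C=C)cc(OCOC)c2OC(C)(C)C=Cc12 | intermediate
14 | 2,4,6-trihydroxybenzaldehyde | O=Cc1c(O)cc(O)cc1O | starting material
15 | prenyl bromide | CC(C)=CCBr | starting material
16 | 2,4,6-trihydroxy-3-(3-methylbut-2-enyl)benzaldehyde | O=Cc1c(O)cc(O)c(CC=C(C)C)c1O | intermediate
17 | 2-hydroxy-4,6-bis(methoxymethoxy)-3-(3-methylbut-2-enyl)benzaldehyde | O=Cc1c(O)c(CC=C(C)C)c(OCOC)cc1OCOC | intermediate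
18 | 4,6-bis(methoxymethoxy)-3-(3-methylbut-2-enyl)-2-(triisopropylsilyloxy)benzaldehyde | O=Cc1c(O[Si](C(C)C)(C(C)C)C(C)C)c(CC=C(C)C)c(OCOC)cc1OCOC | intermediate
19 | lithium acetylide of 13 (not isolated) | [Li]C#Cc1c(C(C)(C)C=C)cc(OCOC)c2OC(C)(C)C=Cc12 | intermediate
20 | racemic propargylic alcohol from 18 and 19 | OC(C#Cc1c(C(C)(C)C=C)cc(OCOC)c2OC(C)(C)C=Cc12)c1c(O[Si](C(C)C)(C(C)C)C(C)C)c(CC=C(C)C)c(OCOC)cc1OCOC | intermediate
21 | O-triisopropylsilyl alkynone | O=C(C#Cc1c(C(C)(C)C=C)cc(OCOC)c2OC(C)(C)C=Cc12)c1c(O[Si](C(C)C)(C(C)C)C(C)C)c(CC=C(C)C)c(OCOC)cc1OCOC | intermediate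
22 | 2-hydroxyaryl alkynone (precursor of the key step) | O=C(C#Cc1c(C(C)(C)C=C)cc(OCOC)c2OC(C)(C)C=Cc12)c1c(O)c(CC=C(C)C)c(OCOC)cc1OCOC | intermediate
23 | (E)-3-(diethylamino) enaminone (not isolated) | O=C(/C=C(/N(CC)CC)c1c(C(C)(C)C=C)cc(OCOC)c2OC(C)(C)C=Cc12)c1c(O)c(CC=C(C)C)c(OCOC)cc1OCOC | intermediate
24 | 3-deoxyflavone 5,7,4′-tris-MOM ether (product of the key step) | O=c1cc(-c2c(C(C)(C)C=C)cc(OCOC)c3OC(C)(C)C=Cc23)oc2c(CC=C(C)C)c(OCOC)cc(OCOC)c12 | intermediate
25 | 3-lithioflavone (not isolated) | [Li]c1c(-c2c(C(C)(C)C=C)cc(OCOC)c3OC(C)(C)C=Cc23)oc2c(CC=C(C)C)c(OCOC)cc(OCOC)c2c1=O | intermediate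
26 | flavone-3-boronic acid dimethyl ester (not isolated) | COB(OC)c1c(-c2c(C(C)(C)C=C)cc(OCOC)c3OC(C)(C)C=Cc23)oc2c(CC=C(C)C)c(OCOC)cc(OCOC)c2c1=O | intermediate
27 | flavonol 5,7,4′-tris-MOM ether | O=c1c(O)c(-c2c(C(C)(C)C=C)cc(OCOC)c3OC(C)(C)C=Cc23)oc2c(CC=C(C)C)c(OCOC)cc(OCOC)c12 | intermediate
28 | CNP0241222.0 | C=CC(C)(C)c1cc(O)c2c(c1-c1oc3c(CC=C(C)C)c(O)cc(O)c3c(=O)c1O)C=CC(C)(C)O2 | target

Total step count: 17. Longest linear sequence: 14 (steps 1–8, then 12–17).

**Steps most likely to fail**

Step 15. The conjugate addition of the amine at the shielded alkyne carbon may be slow. Direct closure of the phenoxide at the α-carbon (5-exo) or unspecific decay of the ynone could then compete. The fallback separates the two events and sets out from silyl alkynone 21. With the phenol still masked, the smaller and more nucleophilic pyrrolidine is forced onto the alkyne (neat or in EtOH, 60 °C). This gives the O-silyl pyrrolidino enaminone F1, and no ring closure of either kind is possible at this stage. Bu4NF in THF (0 °C → rt) then frees the phenoxide. It can attack only the amine-bearing carbon, and loss of pyrrolidine gives flavone 24, where the route is rejoined.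

Step 5. Reductive elimination to the quaternary carbon may be slow next to the nitrile. Hydrodebromination or base-induced consumption of the aldehyde could then take over. The fallback sets out from bromide 7 and uses a γ-selective Suzuki–Miyaura allyl–aryl coupling. The conditions are prenylboronic acid pinacol ester, Pd(OAc)2 with a bulky biaryl monophosphine of the type selected for branched products, aq. K3PO4, MeCN, 70 °C. SE2′ transmetalation puts palladium on the tertiary allyl terminus, and fast reductive elimination gives the 1,1-dimethylallyl nitrile 10 directly. The route is rejoined there and step 6 is dropped.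

Step 16. Three things may go wrong:
- deprotonation at the doubly activated C8 methylene instead of C3;
- ring opening of the C3 anion by expulsion of the O1 phenoxide;
- slow capture by the borate in the shadow of ring B.

The fallback replaces C–H metalation by halogen–metal exchange and sets out from silyl alkynone 21.
- Pyrrolidine gives the O-silyl pyrrolidino enaminone F1 as above.
- I2/Et3N in CH2Cl2 at 0 °C iodinates its strongly nucleophilic α-carbon, which is far more electron-rich than the isolated alkenes, to give the α-iodoenaminone F2.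
- Bu4NF releases the phenoxide, which closes ring C with loss of pyrrolidine to give the 3-iodoflavone F3.
- iPrMgCl·LiCl (THF, −40 °C) gives the 3-magnesioflavone F4 by iodine–magnesium exchange.
- B(OMe)3 converts F4 into boronate 26, where the route is rejoined for the peroxide oxidation to 27.

**Further compounds**

F0 | step 5 | none | none
F1 | step 15 | O-triisopropylsilyl (E)-3-(pyrrolidin-1-yl) enaminone | O=C(/C=C(/N1CCCC1)c1c(C(C)(C)C=C)cc(OCOC)c2OC(C)(C)C=Cc12)c1c(O[Si](C(C)C)(C(C)C)C(C)C)c(CC=C(C)C)c(OCOC)cc1OCOC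
F2 | step 16 | O-triisopropylsilyl 2-iodo-3-(pyrrolidin-1-yl) enaminone (E/Z not defined) | O=C(C(I)=C(N1CCCC1)c1c(C(C)(C)C=C)cc(OCOC)c2OC(C)(C)C=Cc12)c1c(O[Si](C(C)C)(C(C)C)C(C)C)c(CC=C(C)C)c(OCOC)cc1OCOC
F3 | step 16 | 3-iodoflavone 5,7,4′-tris-MOM ether | O=c1c(I)c(-c2c(C(C)(C)C=C)cc(OCOC)c3OC(C)(C)C=Cc23)oc2c(CC=C(C)C)c(OCOC)cc(OCOC)c12
F4 | step 16 | 3-(chloromagnesio)flavone 5,7,4′-tris-MOM ether | Cl[Mg]c1c(-c2c(C(C)(C)C=C)cc(OCOC)c3OC(C)(C)C=Cc23)oc2c(CC=C(C)C)c(OCOC)cc(OCOC)c2c1=O
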